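In a one-step world each substrate that reacts takes one partner, and the products stop at the smaller charge.

| flask | substrate | partner | protic impurity | remark | time |
|---|---|---|---|---|---|
| cedar | 7 mM | 6 mM | 1.5 mM | run made earlier |  |
| maple | 11 mM | 6 mM | 1.5 mM | run made earlier |  |
| flask | 5.0 mM | 6.00 mM | 1.50 mM |  | 6.0 min |

- cedar (time / min: target / %, isomer of the product / %): 0.833: 32.9, 33.0; 1.50: 31.9, 32.4; 2.50: 31.9, 30.4; 3.00: 31.2, 31.1; 4.00: 33.2, 31.4; 5.00: 33.4, 31.3
- maple (time / min: target / %, isomer of the product / %): 0.417: 20.0, 18.9; 0.667: 21.9, 20.9; 1.00: 20.7, 21.2; 2.00: 20.4, 20.9; 3.00: 20.6, 19.7; 5.00: 20.0, 21.6

(readings scatter by 1 percentage point)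

- the numbers in the tables scatter by 1 percentage point (one standard deviation)
- a reading or a percentage of target counts all its forms, free or not
- the reaction counts as stopped when no species that holds the substrate changes by six tenths of a point or more over the second half of the time

* which holds at 6.0 min: what has brought the reaction to rest, or that it has not come to rest (all of the substrate has reacted / it is still moving / the partner has run out first / forward and back rates have come level)
* target at 6.0 min, in percent of the substrate charged
* isomer of the product at 6.0 min, in percent of the substrate charged

The earlier runs break that count. At its last reading cedar holds 4.53 mM of target and isomer of the product together, and maple holds 4.58 mM, although maple was charged with more substrate. Both readings stand near c(partner) − c(protic impurity), not near c(partner). In the new flask that difference is 4.50 mM of usable partner, the turnovers that remain once each protic impurity has taken one partner.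

Turned round, substrate gives out before partner in the new flask if c(substrate) stands below that figure. The charge of 5.0 mM stands 0.500 mM above it, so partner is the limiting reagent and the two products can take up 90.0% of the substrate. Target and isomer of the product share the readings about evenly, so this reckoning gives about 45.0% of each. The asked time of 6.0 min is later than cedar's first reading at 0.833 min, where the plateau already stands.

The forecast says: the partner has run out first, with target 44.9% (43.5% to 46.2%) and isomer of the product 44.6% (43.2% to 45.9%), the substrate being “still above 4.5 mM, so partner runs out first”.

The flask gives: the partner has run out first, with target 45.2% and isomer of the product 44.8%.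

    substrate ⇌ tight pair (K = 0.0180, k = 0.120 /s)
    tight pair ⇌ loose pair (K = 2.10, k = 390 /s)
    partner + tight pair → target (k = 7700 /M/s)
    partner + loose pair → isomer of the product (k = 3800 /M/s)
    tight pair → side product (k = 0.00870 /s)
    partner + protic impurity → quenched reagent (k = 550 /M/s)
    crystals ⇌ target, rate k7*(cs7 - [target]) while solid is left; crystals form when [target] > cs7 (solubility = 0.590 mM, k = 6.30 /s)

At 6.00 min the flask holds partner at 0%, substrate at 9.0% and 1.50 mM of quenched reagent, so the 4.50 mM of usable partner has gone to target and isomer of the product. The step from tight pair to loose pair, both ways, is the main reason that target in the flask stands at 45.2%: the run without that step puts target at 90.0%. The forecast would fail if usable partner passed c(substrate). With 15 mM of partner and the other charges held, usable partner is 13.5 mM, so substrate should give out first, leaving 56.7% of the partner. That neighbour flask ends with substrate at 0%, partner at 57%, target at 54.2% and isomer of the product at 45.8%.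

The numbers in the tables are simulated for an exercise; noise was put on by code.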